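**Plan**

1. Retrosynthesis: the (Z)-coumarate is cut at its C=C bond and at the C15–O ester bond. The C17 methyl is traced back to an ester and ring B is opened at C6–C7 and C8–C9, which releases ethyl propiolate and a ring A iodide (C6–I) that carries the side chain as a (Z)-C9=C11 alkene. That alkene is cut (Wittig) into a ring A aldehyde and a C11–C15 phosphonium salt; C6 is traced to a C5 ketone and C9 to an allyl group on C10.
2. Forward: ring A is bought as ketoisophorone and dressed first (quaternary C10, then C6 and C9), the side chain is joined by a (Z)-selective Wittig reaction, ring B is closed last by a radical [4+2] annulation, and the coumarate is built at the end.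
3. Feature used: in ring B the C7=C8 double bond lies between the C6 methylene and the C9 methine, C7 carries only H and C8 only the C17 methyl. A two-carbon alkyne H–C≡C–CO2Et can therefore be inserted between a C6 radical and the C9=C11 alkene, which hang trans-diequatorially from C5 and C10 of the finished ring A.
4. Stereochemistry: C2 by Ru-catalysed transfer hydrogenation; C10 by Pd-catalysed decarboxylative allylation (catalyst control); C5 by hydroboration anti to the axial methyl groups on C4 and C10; C9 in the radical ring closure, relayed from C10 through 1,3-allylic strain of the (Z)-alkene; C13 bought with methyl hydrogen (R)-3-methylglutarate; the (Z)-ester by a diaryl phosphonoacetate olefination.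
5. Atom numbers are labdane numbers: C1–C10 decalin, C11–C16 side chain, C17 on C8, C18 and C19 on C4, C20 on C10. TBS = tert-butyldimethylsilyl.

Key step: step 16

Assumption: the facial sense of the Ru/TsDPEN and Pd/PHOX catalysts is taken over from the parent substrates (alkenyl ketones, 2-methylcyclohexanone enol carbonates); if either proved opposite on this substrate, the mirror-image ligand would be used.

**Route**

Step 1
Reactants: 1 ketoisophorone (2,6,6-trimethylcyclohex-2-ene-1,4-dione)
Product: 2 (S)-4-hydroxy-2,6,6-trimethylcyclohex-2-en-1-one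
Conditions: RuCl[(S,S)-TsDPEN](p-cymene) (1 mol %), i-PrOH, 25 °C
Reagents that add atoms: none
Why: Asymmetric transfer hydrogenation should reduce only the C4 carbonyl (the other one is flanked by the gem-dimethyl carbon), with the alkenyl group playing the role of the aryl group in the usual model so that the (S)-carbinol, C2 of the target, is expected.

Step 2
Reactants: 2 (S)-4-hydroxy-2,6,6-trimethylcyclohex-2-en-1-one
Product: 3 (S)-4-(tert-butyldimethylsilyloxy)-2,6,6-trimethylcyclohex-2-en-1-one
Conditions: TBSCl, imidazole, DMF, 25 °C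
Reagents that add atoms: tert-butyldimethylsilyl chloride, CC(C)(C)[Si](C)(C)Cl
Why: Standard silylation of a secondary alcohol gives an ether that should survive every later base, hydride, radical and Pd step.

Step 3
Reactants: 3 (S)-4-(tert-butyldimethylsilyloxy)-2,6,6-trimethylcyclohex-2-en-1-one
Product: 5 allyl (R)-4-(tert-butyldimethylsilyloxy)-2,6,6-trimethylcyclohex-1-en-1-yl carbonate, via lithium enolate 4 (not isolated)
Conditions: LiBH(s-Bu)3, THF, −78 °C; then allyl chloroformate, −78 to 0 °C
Reagents that add atoms: allyl chloroformate, C=CCOC(=O)Cl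
Why: Conjugate hydride addition to the β-unsubstituted enone (1,2-attack is blocked by the flanking quaternary carbon) should give the tetrasubstituted enolate regiospecifically, and the hard chloroformate acylates it on oxygen (enol carbonate formation).

Step 4
Reactants: 5 allyl (R)-4-(tert-butyldimethylsilyloxy)-2,6,6-trimethylcyclohex-1-en-1-yl carbonate
Product: 6 (2S,4S)-2-allyl-4-(tert-butyldimethylsilyloxy)-2,6,6-trimethylcyclohexan-1-one (allyl cis to the silyloxy group)
Conditions: Pd2(dba)3 (2.5 mol %), (R)-t-Bu-PHOX (6 mol %), THF, 25 °C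
Reagents that add atoms: none
Why: Decarboxylative asymmetric allylic alkylation (Tsuji–Trost type): zerovalent palladium ionises the allyl carbonate, CO2 is lost and the enolate/π-allyl pair recombines at carbon to form quaternary C10, with the PHOX ligand rather than the remote silyloxy group expected to choose the enolate face; the minor trans diastereomer should be removable by chromatography.

Step 5
Reactants: 6 (2S,4S)-2-allyl-4-(tert-butyldimethylsilyloxy)-2,6,6-trimethylcyclohexan-1-one
Product: 7 (2R,4S)-4-(tert-butyldimethylsilyloxy)-2,6,6-trimethyl-2-[(E)-prop-1-enyl]cyclohexan-1-one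
Conditions: RuHCl(CO)(PPh3)3 (5 mol %), toluene, 80 °C
Reagents that add atoms: none
Why: Ruthenium hydride addition–elimination (alkene isomerisation) moves the terminal double bond one position inward to the more stable propenyl group and cannot go further because C10 is quaternary.

Step 6
Reactants: 7 (2R,4S)-4-(tert-butyldimethylsilyloxy)-2,6,6-trimethyl-2-[(E)-prop-1-enyl]cyclohexan-1-one
Product: 8 (1R,5S)-5-(tert-butyldimethylsilyloxy)-1,3,3-trimethyl-2-methylidene-1-[(E)-prop-1-enyl]cyclohexane
Conditions: Ph3PCH3Br, KOt-Bu, toluene, 110 °C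
Reagents that add atoms: methyltriphenylphosphonium bromide, C[P+](c1ccccc1)(c1ccccc1)c1ccccc1.[Br-]
Why: Wittig methylenation under forcing conditions installs C6; the ketone has no α-hydrogen, so the hot ylide can only add to the carbonyl group.

Step 7
Reactants: 8 (1R,5S)-5-(tert-butyldimethylsilyloxy)-1,3,3-trimethyl-2-methylidene-1-[(E)-prop-1-enyl]cyclohexane
Product: 10 [(1S,4S,6R)-4-(tert-butyldimethylsilyloxy)-2,2,6-trimethyl-6-[(E)-prop-1-enyl]cyclohexyl]methanol, via B-alkyl-9-BBN adduct 9 (not isolated)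
Conditions: 9-BBN, THF, 0 to 60 °C; then NaOH, H2O2, 0 °C to rt
Reagents that add atoms: hydrogen peroxide, OO
Why: Hydroboration–oxidation: 9-BBN reacts with the 1,1-disubstituted alkene far faster than with the trans-1,2-disubstituted one and should approach anti to the two syn-axial methyl groups on C4 and C10, so H is delivered to C5 trans to the C10 methyl (new stereocentre C5).

Step 8
Reactants: 10 [(1S,4S,6R)-4-(tert-butyldimethylsilyloxy)-2,2,6-trimethyl-6-[(E)-prop-1-enyl]cyclohexyl]methanol
Product: 12 (1S,2S,5S)-5-(tert-butyldimethylsilyloxy)-2-(hydroxymethyl)-1,3,3-trimethylcyclohexane-1-carbaldehyde (in equilibrium with its five-membered lactol), via ozonide 11 (not isolated)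
Conditions: O3, CH2Cl2, −78 °C; then PPh3, −78 °C to rt
Reagents that add atoms: ozone, [O-][O+]=O
Why: Ozonolysis with reductive work-up cleaves the only remaining C=C bond and turns C9 into the aldehyde.

Step 9
Reactants: 13 methyl hydrogen (R)-3-methylglutarate
Product: 14 methyl (R)-5-hydroxy-3-methylpentanoate
Conditions: BH3·SMe2, THF, 0 °C to rt; MeOH quench
Reagents that add atoms: none
Why: Borane reduces a carboxylic acid much faster than an ester (through the acyloxyborane), which differentiates the two chain ends without touching the stereocentre that becomes C13.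

Step 10
Reactants: 14 methyl (R)-5-hydroxy-3-methylpentanoate
Product: 15 methyl (R)-5-(tert-butyldimethylsilyloxy)-3-methylpentanoate
Conditions: TBSCl, imidazole, DMF, 0 °C to rt
Reagents that add atoms: tert-butyldimethylsilyl chloride, CC(C)(C)[Si](C)(C)Cl
Why: Standard silylation protects the future C15 hydroxyl and prevents lactonisation.

Step 11
Reactants: 15 methyl (R)-5-(tert-butyldimethylsilyloxy)-3-methylpentanoate
Product: 16 (S)-5-(tert-butyldimethylsilyloxy)-3-methylpentan-1-ol
Conditions: LiAlH4, THF, 0 °C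
Reagents that add atoms: none
Why: Hydride reduction of the ester gives the primary alcohol at C11.

Step 12
Reactants: 16 (S)-5-(tert-butyldimethylsilyloxy)-3-methylpentan-1-ol
Product: 17 (R)-tert-butyl[(5-iodo-3-methylpentyl)oxy]dimethylsilane
Conditions: I2, PPh3, imidazole, CH2Cl2, 0 °C to rt
Reagents that add atoms: iodine, II
Why: Appel-type iodination (alkoxyphosphonium ion, SN2 by iodide) of an unhindered primary alcohol.

Step 13
Reactants: 17 (R)-tert-butyl[(5-iodo-3-methylpentyl)oxy]dimethylsilane
Product: 18 [(R)-5-(tert-butyldimethylsilyloxy)-3-methylpentyl]triphenylphosphonium iodide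
Conditions: PPh3, i-Pr2NEt (0.1 equiv), MeCN, 80 °C
Reagents that add atoms: triphenylphosphine, c1ccc(cc1)P(c1ccccc1)c1ccccc1
Why: SN2 quaternisation of the phosphine by a primary iodide, with a trace of amine to protect the silyl ether.

Step 14
Reactants: 12 (1S,2S,5S)-5-(tert-butyldimethylsilyloxy)-2-(hydroxymethyl)-1,3,3-trimethylcyclohexane-1-carbaldehyde; 18 [(R)-5-(tert-butyldimethylsilyloxy)-3-methylpentyl]triphenylphosphonium iodide
Product: 20 [(1S,4S,6R)-4-(tert-butyldimethylsilyloxy)-6-[(1Z,4S)-6-(tert-butyldimethylsilyloxy)-4-methylhex-1-enyl]-2,2,6-trimethylcyclohexyl]methanol, via phosphonium ylide 19 (not isolated)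
Conditions: 18 (1.4 equiv), NaN(SiMe3)2 (2.4 equiv in all, one of them for the lactol OH), THF, −78 °C to rt
Reagents that add atoms: none
Why: Wittig olefination: the non-stabilised, lithium-free ylide should add to the aldehyde form of the lactol under kinetic control (cis-oxaphosphetane) to give the (Z)-C9=C11 alkene.

Step 15
Reactants: 20 [(1S,4S,6R)-4-(tert-butyldimethylsilyloxy)-6-[(1Z,4S)-6-(tert-butyldimethylsilyloxy)-4-methylhex-1-enyl]-2,2,6-trimethylcyclohexyl]methanol
Product: 21 [(1S,4S,6R)-4-(tert-butyldimethylsilyloxy)-6-[(1Z,4S)-6-(tert-butyldimethylsilyloxy)-4-methylhex-1-enyl]-2,2,6-trimethylcyclohexyl]methyl iodide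
Conditions: I2, PPh3, imidazole, toluene, rt to 60 °C
Reagents that add atoms: iodine, II
Why: Appel-type iodination of the primary C6 alcohol, which supplies the radical precursor.

Step 16
Reactants: 21 [(1S,4S,6R)-4-(tert-butyldimethylsilyloxy)-6-[(1Z,4S)-6-(tert-butyldimethylsilyloxy)-4-methylhex-1-enyl]-2,2,6-trimethylcyclohexyl]methyl iodide; 22 ethyl propiolate
Product: 26 ethyl (13S)-2α,15-bis(tert-butyldimethylsilyloxy)labd-7-en-17-oate (5α-H, 9α-H, 10β-CH3), via primary alkyl radical 23 (not isolated), via vinyl radical 24 (not isolated), via secondary alkyl radical 25 (not isolated)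
Conditions: 22 (5 equiv), Bu3SnH (1.3 equiv, added over 8 h), AIBN (0.2 equiv), benzene (0.01 M in 21), 80 °C
Reagents that add atoms: none
Why: Bu3Sn• abstracts iodine from 21; the primary C6 radical 23, which cannot cyclise itself (4-exo or 5-endo only), adds to the unsubstituted terminus of ethyl propiolate (C6–C7), and the linear α-(ethoxycarbonyl)vinyl radical 24 closes ring B by attack on C9 of the (Z)-alkene (C8–C9) before the secondary radical 25 takes hydrogen from Bu3SnH. The closest known reaction type is the tandem radical addition–cyclisation (radical annulation) of alkyl halides with electron-poor alkynes, combined with 6-exo vinyl radical cyclisation. Ring B is closed in the 6-exo-trig mode through a chair-like transition state on the locked ring A chair, in which C6 and the alkenyl group are trans-diequatorial. C9 is the only new stereocentre and should be controlled by C10: 1,3-allylic strain of the (Z)-alkene holds C12 over the small C10 methyl and away from C5, so C8 can reach only the face of C9 that leaves C11 equatorial and cis to the C10 methyl (9α-H). The step needs chemoselectivity (addition of 23 to the alkyne faster than hydrogen transfer, and hydrogen transfer to 25 faster than a second addition), which slow addition of the stannane to an excess of alkyne and the shielding of C11 in 25 are meant to secure. It also needs regioselectivity (terminal attack, exo closure), which the polarity match of the nucleophilic radical with the propiolate and the 6-exo over 7-endo preference should secure.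

Step 17
Reactants: 26 ethyl (13S)-2α,15-bis(tert-butyldimethylsilyloxy)labd-7-en-17-oate
Product: 27 (13S)-2α,15-bis(tert-butyldimethylsilyloxy)labd-7-en-17-ol
Conditions: i-Bu2AlH (2.5 equiv), CH2Cl2, −78 °C
Reagents that add atoms: none
Why: 1,2-Reduction of the conjugated ester by the electrophilic aluminium hydride gives the allylic alcohol and leaves the C7=C8 bond in place.

Step 18
Reactants: 27 (13S)-2α,15-bis(tert-butyldimethylsilyloxy)labd-7-en-17-ol
Product: 29 (13S)-2α,15-bis(tert-butyldimethylsilyloxy)labd-7-ene, via pyridinium sulfate monoester 28 (not isolated)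
Conditions: SO3·pyridine, THF, 0 °C; then LiAlH4, 0 °C to rt
Reagents that add atoms: none
Why: Deoxygenation of the primary allylic alcohol through its sulfate monoester: hydride displaces sulfate by SN2 at C17 without allylic transposition and so gives the C17 methyl.

Step 19
Reactants: 29 (13S)-2α,15-bis(tert-butyldimethylsilyloxy)labd-7-ene
Product: 30 (13S)-2α-(tert-butyldimethylsilyloxy)labd-7-en-15-ol
Conditions: camphorsulfonic acid (0.1 equiv), MeOH/CH2Cl2 1:1, 0 °C
Reagents that add atoms: none
Why: Acid-catalysed methanolysis should remove the unhindered primary silyl ether much faster than the secondary one on ring A (selective desilylation).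

Step 20
Reactants: 30 (13S)-2α-(tert-butyldimethylsilyloxy)labd-7-en-15-ol; 31 (diphenoxyphosphoryl)acetic acid
Product: 32 (13S)-2α-(tert-butyldimethylsilyloxy)labd-7-en-15-yl (diphenoxyphosphoryl)acetate
Conditions: EDC·HCl, DMAP (0.1 equiv), CH2Cl2, 0 °C to rt
Reagents that add atoms: none
Why: Steglich-type carbodiimide esterification of the only free hydroxyl group.

Step 21
Reactants: 32 (13S)-2α-(tert-butyldimethylsilyloxy)labd-7-en-15-yl (diphenoxyphosphoryl)acetate; 33 4-(tert-butyldimethylsilyloxy)benzaldehyde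
Product: 34 (13S)-2α-(tert-butyldimethylsilyloxy)labd-7-en-15-yl (Z)-3-[4-(tert-butyldimethylsilyloxy)phenyl]prop-2-enoate
Conditions: NaH, THF, 0 °C; then 33, −78 to −20 °C
Reagents that add atoms: none
Why: Horner–Wadsworth–Emmons olefination with a diaryl phosphonoacetate, whose electron-poor phosphorus makes elimination from the first-formed adduct fast and should therefore give the (Z)-cinnamate under kinetic control.

Step 22
Reactants: 34 (13S)-2α-(tert-butyldimethylsilyloxy)labd-7-en-15-yl (Z)-3-[4-(tert-butyldimethylsilyloxy)phenyl]prop-2-enoate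
Product: 35 (2S,5S,9S,10S,13S)-2-hydroxylabd-7-en-15-yl (Z)-3-(4-hydroxyphenyl)prop-2-enoate (CNP0301213.1)
Conditions: HF·pyridine, pyridine, THF, 0 °C to rt, light excluded
Reagents that add atoms: none
Why: Fluoride cleaves the aryl and the secondary alkyl silyl ether under mildly acidic conditions that should neither isomerise the (Z)-alkene nor cleave the ester.

**Compound list**

1 | ketoisophorone (2,6,6-trimethylcyclohex-2-ene-1,4-dione) | CC1=CC(=O)CC(C)(C)C1=O | starting material
2 | (S)-4-hydroxy-2,6,6-trimethylcyclohex-2-en-1-one | CC1(C)C[C@H](O)C=C(C)C1=O | intermediate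
3 | (S)-4-(tert-butyldimethylsilyloxy)-2,6,6-trimethylcyclohex-2-en-1-one | CC1(C)C[C@H](O[Si](C)(C)C(C)(C)C)C=C(C)C1=O | intermediate
4 | lithium (R)-4-(tert-butyldimethylsilyloxy)-2,6,6-trimethylcyclohex-1-en-1-olate | CC1(C)C[C@H](O[Si](C)(C)C(C)(C)C)CC(C)=C1[O-].[Li+] | intermediate (not isolated)
5 | allyl (R)-4-(tert-butyldimethylsilyloxy)-2,6,6-trimethylcyclohex-1-en-1-yl carbonate | CC1(C)C[C@H](O[Si](C)(C)C(C)(C)C)CC(C)=C1OC(=O)OCC=C | intermediate
6 | (2S,4S)-2-allyl-4-(tert-butyldimethylsilyloxy)-2,6,6-trimethylcyclohexan-1-one | CC1(C)C[C@H](O[Si](C)(C)C(C)(C)C)C[C@](C)(CC=C)C1=O | intermediate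
7 | (2R,4S)-4-(tert-butyldimethylsilyloxy)-2,6,6-trimethyl-2-[(E)-prop-1-enyl]cyclohexan-1-one | CC1(C)C[C@H](O[Si](C)(C)C(C)(C)C)C[C@](C)(/C=C/C)C1=O | intermediate
8 | (1R,5S)-5-(tert-butyldimethylsilyloxy)-1,3,3-trimethyl-2-methylidene-1-[(E)-prop-1-enyl]cyclohexane | C=C1C(C)(C)C[C@H](O[Si](C)(C)C(C)(C)C)C[C@]1(C)/C=C/C | intermediate
9 | 9-{[(1S,4S,6R)-4-(tert-butyldimethylsilyloxy)-2,2,6-trimethyl-6-[(E)-prop-1-enyl]cyclohexyl]methyl}-9-borabicyclo[3.3.1]nonane | C(B1C2CCCC1CCC2)[C@H]1C(C)(C)C[C@H](O[Si](C)(C)C(C)(C)C)C[C@]1(C)/C=C/C | intermediate (not isolated)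
10 | [(1S,4S,6R)-4-(tert-butyldimethylsilyloxy)-2,2,6-trimethyl-6-[(E)-prop-1-enyl]cyclohexyl]methanol | OC[C@H]1C(C)(C)C[C@H](O[Si](C)(C)C(C)(C)C)C[C@]1(C)/C=C/C | intermediate
11 | ozonide of 10 (3-methyl-1,2,4-trioxolan-5-yl group in place of the propenyl group) | OC[C@H]1C(C)(C)C[C@H](O[Si](C)(C)C(C)(C)C)C[C@]1(C)C1OOC(C)O1 | intermediate (not isolated)
12 | (1S,2S,5S)-5-(tert-butyldimethylsilyloxy)-2-(hydroxymethyl)-1,3,3-trimethylcyclohexane-1-carbaldehyde (open form of the lactol) | OC[C@H]1C(C)(C)C[C@H](O[Si](C)(C)C(C)(C)C)C[C@]1(C)C=O | intermediate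
13 | methyl hydrogen (R)-3-methylglutarate | COC(=O)C[C@H](C)CC(=O)O | starting material
14 | methyl (R)-5-hydroxy-3-methylpentanoate | COC(=O)C[C@H](C)CCO | intermediate
15 | methyl (R)-5-(tert-butyldimethylsilyloxy)-3-methylpentanoate | COC(=O)C[C@H](C)CCO[Si](C)(C)C(C)(C)C | intermediate
16 | (S)-5-(tert-butyldimethylsilyloxy)-3-methylpentan-1-ol | OCC[C@H](C)CCO[Si](C)(C)C(C)(C)C | intermediate
17 | (R)-tert-butyl[(5-iodo-3-methylpentyl)oxy]dimethylsilane | ICC[C@H](C)CCO[Si](C)(C)C(C)(C)C | intermediate
18 | [(R)-5-(tert-butyldimethylsilyloxy)-3-methylpentyl]triphenylphosphonium iodide | [I-].c1ccccc1[P+](c1ccccc1)(c1ccccc1)CC[C@H](C)CCO[Si](C)(C)C(C)(C)C | intermediate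
19 | [5-(tert-butyldimethylsilyloxy)-3-methylpentylidene]triphenylphosphorane (configuration as in 18) | c1ccccc1P(c1ccccc1)(c1ccccc1)=CC[C@H](C)CCO[Si](C)(C)C(C)(C)C | intermediate (not isolated)
20 | [(1S,4S,6R)-4-(tert-butyldimethylsilyloxy)-6-[(1Z,4S)-6-(tert-butyldimethylsilyloxy)-4-methylhex-1-enyl]-2,2,6-trimethylcyclohexyl]methanol | OC[C@H]1C(C)(C)C[C@H](O[Si](C)(C)C(C)(C)C)C[C@]1(C)/C=C\C[C@H](C)CCO[Si](C)(C)C(C)(C)C | intermediate
21 | [(1S,4S,6R)-4-(tert-butyldimethylsilyloxy)-6-[(1Z,4S)-6-(tert-butyldimethylsilyloxy)-4-methylhex-1-enyl]-2,2,6-trimethylcyclohexyl]methyl iodide | IC[C@H]1C(C)(C)C[C@H](O[Si](C)(C)C(C)(C)C)C[C@]1(C)/C=C\C[C@H](C)CCO[Si](C)(C)C(C)(C)C | intermediate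
22 | ethyl propiolate | CCOC(=O)C#C | starting material
23 | primary C6 radical from 21 | [CH2][C@H]1C(C)(C)C[C@H](O[Si](C)(C)C(C)(C)C)C[C@]1(C)/C=C\C[C@H](C)CCO[Si](C)(C)C(C)(C)C | intermediate (not isolated)
24 | α-(ethoxycarbonyl)vinyl radical at C8 (adduct of 23 and 22) | CCOC(=O)[C]=CC[C@H]1C(C)(C)C[C@H](O[Si](C)(C)C(C)(C)C)C[C@]1(C)/C=C\C[C@H](C)CCO[Si](C)(C)C(C)(C)C | intermediate (not isolated)
25 | cyclised secondary C11 radical | CCOC(=O)C1=CC[C@H]2C(C)(C)C[C@H](O[Si](C)(C)C(C)(C)C)C[C@]2(C)[C@H]1[CH]C[C@H](C)CCO[Si](C)(C)C(C)(C)C | intermediate (not isolated)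
26 | ethyl (13S)-2α,15-bis(tert-butyldimethylsilyloxy)labd-7-en-17-oate | CCOC(=O)C1=CC[C@H]2C(C)(C)C[C@H](O[Si](C)(C)C(C)(C)C)C[C@]2(C)[C@H]1CC[C@H](C)CCO[Si](C)(C)C(C)(C)C | intermediate
27 | (13S)-2α,15-bis(tert-butyldimethylsilyloxy)labd-7-en-17-ol | OCC1=CC[C@H]2C(C)(C)C[C@H](O[Si](C)(C)C(C)(C)C)C[C@]2(C)[C@H]1CC[C@H](C)CCO[Si](C)(C)C(C)(C)C | intermediate
28 | pyridinium (13S)-2α,15-bis(tert-butyldimethylsilyloxy)labd-7-en-17-yl sulfate | [O-]S(=O)(=O)OCC1=CC[C@H]2C(C)(C)C[C@H](O[Si](C)(C)C(C)(C)C)C[C@]2(C)[C@H]1CC[C@H](C)CCO[Si](C)(C)C(C)(C)C.c1cc[nH+]cc1 | intermediate (not isolated)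
29 | (13S)-2α,15-bis(tert-butyldimethylsilyloxy)labd-7-ene | CC1=CC[C@H]2C(C)(C)C[C@H](O[Si](C)(C)C(C)(C)C)C[C@]2(C)[C@H]1CC[C@H](C)CCO[Si](C)(C)C(C)(C)C | intermediate
30 | (13S)-2α-(tert-butyldimethylsilyloxy)labd-7-en-15-ol | CC1=CC[C@H]2C(C)(C)C[C@H](O[Si](C)(C)C(C)(C)C)C[C@]2(C)[C@H]1CC[C@H](C)CCO | intermediate
31 | (diphenoxyphosphoryl)acetic acid | OC(=O)CP(=O)(Oc1ccccc1)Oc1ccccc1 | starting material
32 | (13S)-2α-(tert-butyldimethylsilyloxy)labd-7-en-15-yl (diphenoxyphosphoryl)acetate | CC1=CC[C@H]2C(C)(C)C[C@H](O[Si](C)(C)C(C)(C)C)C[C@]2(C)[C@H]1CC[C@H](C)CCOC(=O)CP(=O)(Oc1ccccc1)Oc1ccccc1 | intermediate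
33 | 4-(tert-butyldimethylsilyloxy)benzaldehyde | O=Cc1ccc(O[Si](C)(C)C(C)(C)C)cc1 | starting material
34 | (13S)-2α-(tert-butyldimethylsilyloxy)labd-7-en-15-yl (Z)-3-[4-(tert-butyldimethylsilyloxy)phenyl]prop-2-enoate | CC1=CC[C@H]2C(C)(C)C[C@H](O[Si](C)(C)C(C)(C)C)C[C@]2(C)[C@H]1CC[C@H](C)CCOC(=O)/C=C\c1ccc(O[Si](C)(C)C(C)(C)C)cc1 | intermediate
35 | (2S,5S,9S,10S,13S)-2-hydroxylabd-7-en-15-yl (Z)-3-(4-hydroxyphenyl)prop-2-enoate | CC1=CC[C@H]2C(C)(C)C[C@H](O)C[C@]2(C)[C@H]1CC[C@H](C)CCOC(=O)/C=C\c1ccc(O)cc1 | target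

**Step count**

Total: 22 steps. Longest linear sequence: 17 steps (steps 1–8 and 14–22, from ketoisophorone); the side-chain branch is steps 9–13.

**Steps most likely to fail**

Step 16. Hydrogen transfer to radical 23 or 24 may outrun C–C bond formation, or radical 25 may add to a second molecule of 22 before it is reduced. The fallback makes the two bonds one after the other, so it no longer needs an intermolecular radical step. It sets out from iodide 21. Zn and LiCl in THF give the alkylzinc iodide F1. Negishi coupling of F1 with (E)-2-bromo-1-iodoprop-1-ene (Pd(dppf)Cl2, THF) at the C–I bond gives the vinyl bromide F2 (C6–C7 formed). Bu3SnH and AIBN in benzene at 80 °C then generate the C8 vinyl radical inside the molecule, and its 6-exo closure onto C9 should give 29 directly with the C17 methyl already in place; the small methyl on C8 also lowers 1,2-allylic strain in the ring closure. The route is rejoined at 29 and steps 17 and 18 are not needed.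

Step 6. The ylide may fail to add to the carbonyl group of 7, which is shielded by two quaternary carbons. The fallback sets out from 7 and uses a Peterson olefination: the smaller and more nucleophilic Me3SiCH2Li with CeCl3 (THF, −78 to 0 °C) should give the β-hydroxysilane F3, and KH in THF eliminates it to 8, where the route is rejoined.

Step 21. The (Z)/(E) ratio of the olefination may be eroded, and the isomers may not separate. The fallback sets out from 30 and makes the (Z)-alkene by hydrogenation instead. Mitsunobu esterification of 30 with 3-(4-hydroxyphenyl)propiolic acid (PPh3, DIAD, THF; the carboxylic acid reacts in preference to the phenol) gives the alkynoate F4. Semihydrogenation over Pd/CaCO3 poisoned with Pb(OAc)2, with quinoline, gives the (Z)-ester F5. HF·pyridine then removes the ring A silyl ether to give 35, so this path replaces steps 20–22 and ends at 35.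

**Further compounds**

F1 | step 16 | {[(1S,4S,6R)-4-(tert-butyldimethylsilyloxy)-6-[(1Z,4S)-6-(tert-butyldimethylsilyloxy)-4-methylhex-1-enyl]-2,2,6-trimethylcyclohexyl]methyl}zinc iodide | I[Zn]C[C@H]1C(C)(C)C[C@H](O[Si](C)(C)C(C)(C)C)C[C@]1(C)/C=C\C[C@H](C)CCO[Si](C)(C)C(C)(C)C
F2 | step 16 | (E)-vinyl bromide: 21 with the CH2I group replaced by CH2–CH=C(Br)CH3 | C/C(Br)=C\C[C@H]1C(C)(C)C[C@H](O[Si](C)(C)C(C)(C)C)C[C@]1(C)/C=C\C[C@H](C)CCO[Si](C)(C)C(C)(C)C
F3 | step 6 | (2R,4S)-4-(tert-butyldimethylsilyloxy)-2,6,6-trimethyl-2-[(E)-prop-1-enyl]-1-[(trimethylsilyl)methyl]cyclohexan-1-ol (either C1 epimer) | C[Si](C)(C)CC1(O)C(C)(C)C[C@H](O[Si](C)(C)C(C)(C)C)C[C@]1(C)/C=C/C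
F4 | step 21 | (13S)-2α-(tert-butyldimethylsilyloxy)labd-7-en-15-yl 3-(4-hydroxyphenyl)prop-2-ynoate | CC1=CC[C@H]2C(C)(C)C[C@H](O[Si](C)(C)C(C)(C)C)C[C@]2(C)[C@H]1CC[C@H](C)CCOC(=O)C#Cc1ccc(O)cc1
F5 | step 21 | (13S)-2α-(tert-butyldimethylsilyloxy)labd-7-en-15-yl (Z)-3-(4-hydroxyphenyl)prop-2-enoate | CC1=CC[C@H]2C(C)(C)C[C@H](O[Si](C)(C)C(C)(C)C)C[C@]2(C)[C@H]1CC[C@H](C)CCOC(=O)/C=C\c1ccc(O)cc1
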